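**Plan**
Numbering used below: cyclohexanone ring C1(isobutyryl)–C9(=O)–C5(geranyl)–C6H2–C7H–C8Me2; trione ring C1–C2(=O)–C3–C4(=O)–C5–C9; C10H2 joins C7 to C11H; cyclopentane C3–C11–C12Me2–C13H2–C14H2.
The retrosynthesis cuts C1–C8 first. C1 is the central carbon of an enolised 2-acyl-1,3-dione (C2, C9 and the isobutyryl carbonyl) and faces C7 directly across a bicyclo[4.3.1]decane, so a cation at C8 on C7 can close the ring C1–C9–C5–C6–C7–C8 between two quaternary carbons.
Further cuts: the C8 methyl groups and C7–C8 (Grignard addition to an ester made by carbonylation), C5–C6 (Michael closure of the seven-membered ring C3–C4–C5–C6–C7–C10–C11), C5–geranyl, then C4–C5 and C1–C2 (Claisen assembly of the trione ring on a cyclopentane-1,1-dicarboxylate) and C10–C11 (radical allylation).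
Forward ring order: cyclopentane (present in 2,2-dimethylcyclopentanone 1), spiro trione ring, seven-membered ring, cyclohexanone ring (cage).
Stereochemistry: an asymmetric hydrogenation with dynamic kinetic resolution sets the ester-bearing carbon (future C3). This is relayed to C11 by anti radical allylation and back to quaternary C3 by anti enolate acylation, which also decides which carbonyl becomes C4 and which C2. C5, C7 and C1 follow from the tether and the cage.

Key step: step 10

Remark: enolisable β-triketones are written as one enol tautomer; 5-methylhexane-2,4-dione and (E)-geranyl bromide are taken as commercial.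

Step 1
Reactants: 1 2,2-dimethylcyclopentan-1-one
Product: 2 methyl 3,3-dimethyl-2-oxocyclopentane-1-carboxylate (racemic)
Conditions: NaH (2.2 equiv), dimethyl carbonate, THF, reflux; aq. HCl
Reagents that add atoms: dimethyl carbonate COC(=O)OC
Why: Claisen-type C-methoxycarbonylation at the only enolisable α-carbon of the ketone, driven by formation of the β-keto ester enolate; the new centre is configurationally labile and is fixed in the next step.

Step 2
Reactants: 2 methyl 3,3-dimethyl-2-oxocyclopentane-1-carboxylate
Product: 3 methyl (1R,2S)-2-hydroxy-3,3-dimethylcyclopentane-1-carboxylate (trans)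
Conditions: RuCl2[(R)-BINAP] (1 mol%), H2 (100 atm), CH2Cl2, 50 °C
Reagents that add atoms: none
Why: Noyori asymmetric hydrogenation of an α-substituted β-keto ester with dynamic kinetic resolution, in which the enantiomers of 2 interconvert through the enol while the chelated ruthenium hydride reduces one of them, which should set C1 as (R) with the trans alcohol (spatially the same isomer as in the parent 2-oxocyclopentanecarboxylate series); only C1 is carried on.

Step 3
Reactants: 3 methyl (1R,2S)-2-hydroxy-3,3-dimethylcyclopentane-1-carboxylate
Product: 4 methyl (1R,2S)-3,3-dimethyl-2-(phenoxycarbonothioyloxy)cyclopentane-1-carboxylate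
Conditions: PhOC(S)Cl, pyridine, DMAP (cat.), CH2Cl2, 0 °C to rt
Reagents that add atoms: O-phenyl chlorothionoformate S=C(Cl)Oc1ccccc1
Why: acylation of the secondary alcohol to a thionocarbonate (the radical precursor of Barton–McCombie chemistry) under conditions too mild to epimerise C1 or to eliminate to the enoate.

Step 4
Reactants: 4 methyl (1R,2S)-3,3-dimethyl-2-(phenoxycarbonothioyloxy)cyclopentane-1-carboxylate; 5 2,3-dibromoprop-1-ene
Product: 6 methyl (1R,2S)-2-(2-bromoprop-2-en-1-yl)-3,3-dimethylcyclopentane-1-carboxylate (trans)
Conditions: (Bu3Sn)2 (1.5 equiv), 5 (5 equiv), hν (sunlamp), benzene, 60 °C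
Reagents that add atoms: none
Why: Keck-type radical allylation by addition and fragmentation, in which the stannyl radical cleaves the thionocarbonate, the cyclopentyl radical adds to the CH2 terminus of 5 and expels a bromine atom that carries the chain through the ditin, and the C–C bond forms anti to the neighbouring ester so that the C1 configuration is copied onto C2 (any cis isomer is removed here because it would lead into the antipodal series).

Step 5
Reactants: 6 methyl (1R,2S)-2-(2-bromoprop-2-en-1-yl)-3,3-dimethylcyclopentane-1-carboxylate
Product: 7 1-methyl 1-phenyl (1R,2R)-2-(2-bromoprop-2-en-1-yl)-3,3-dimethylcyclopentane-1,1-dicarboxylate (phenyl ester trans to the bromoallyl group)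
Conditions: LiN(iPr)2 (1.1 equiv), THF, −78 °C; PhOC(O)Cl, −78 to −30 °C
Reagents that add atoms: phenyl chloroformate O=C(Cl)Oc1ccccc1
Why: C-acylation of the ester enolate by a chloroformate, in which the planar enolate is attacked on the face anti to the adjacent bromoallyl group, so the new phenyl ester is trans and the original methyl ester cis to the side chain and the two carbonyl arms on the new quaternary carbon become chemically distinct.

Step 6
Reactants: 7 1-methyl 1-phenyl (1R,2R)-2-(2-bromoprop-2-en-1-yl)-3,3-dimethylcyclopentane-1,1-dicarboxylate; 8 5-methylhexane-2,4-dione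
Product: 10 1-(2-bromoprop-2-en-1-yl)-2,2-dimethyl-7-(2-methylpropanoyl)spiro[4.5]decane-6,8,10-trione (spiro numbering; written as dienol; the C6 carbonyl next to the acylated C7 is cis to the bromoallyl group), via triketo ester 9 (not isolated)
Conditions: 8 (2.5 equiv), LiN(iPr)2 (5 equiv), THF, −78 to 0 °C; then 7, −78 to 40 °C; aq. HCl
Reagents that add atoms: none
Why: polyketide-type double Claisen sequence in which the terminal carbanion of the β-diketone dianion attacks the more electrophilic phenyl ester and the central carbon of the resulting 3,5,7-triketone then closes onto the neighbouring methyl ester (6-exo-trig Claisen condensation, driven by the acidity of the 2-acyl-1,3,5-trione), so the acylated ring carbon ends next to the carbonyl that is cis to the side chain and the spiro carbon becomes a defined stereocentre without a bond to it being made.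

Step 7
Reactants: 10 1-(2-bromoprop-2-en-1-yl)-2,2-dimethyl-7-(2-methylpropanoyl)spiro[4.5]decane-6,8,10-trione; 11 geranyl bromide [(2E)-1-bromo-3,7-dimethylocta-2,6-diene]
Product: 12 9-[(2E)-3,7-dimethylocta-2,6-dien-1-yl] derivative of 10 (geranyl on the formerly unsubstituted ring carbon; the future C5)
Conditions: NaOMe (2 equiv), MeOH, 0 °C; 11 (1.0 equiv), 0 °C to rt; aq. HCl
Reagents that add atoms: none
Why: C-alkylation of the ambident trione anion by an allylic bromide at its only unsubstituted ring carbon (the classical prenylation of acylphloroglucinol-type triones, favoured over O-alkylation in a protic solvent); the new centre stays enolisable and needs no control.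

Step 8
Reactants: 12 geranylated spiro trione
Product: 14 tricyclic methyl ester: target skeleton without the C1–C8 bond; CO2Me on C7 pointing towards C1 (endo); C1–H enolised, via acrylate 13 (not isolated)
Conditions: Pd(OAc)2 (5 mol%), dppp (6 mol%), CO (5 atm), Et3N, MeOH/DMF, 60 °C; then DBU, rt
Reagents that add atoms: carbon monoxide [C-]#[O+]; methanol CO
Why: palladium-catalysed alkoxycarbonylation of the vinyl bromide gives the α-substituted acrylate, and the trione anion then adds through its geranyl-bearing carbon to the CH2 terminus (intramolecular Michael addition, 7-endo-trig), the tether reaching only the ring face that carries C11 so that C5 is set with the geranyl group exo, while protonation of the ester enolate from the open outer face should place the ester on C7 endo.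

Step 9
Reactants: 14 tricyclic methyl ester
Product: 15 tertiary alcohol: as 14 but C7 carries C(CH3)2OH (the future C8)
Conditions: MeMgBr (6 equiv), CeCl3, THF, −78 to 0 °C; aq. NH4Cl
Reagents that add atoms: methylmagnesium bromide C[Mg]Br
Why: double addition of a methylcerium reagent to the ester, in which the first equivalent turns the triketone into its unreactive enolate, the low basicity of the cerium reagent avoids enolisation of the intermediate methyl ketone (and so epimerisation at C7), and the C4 ketone between two quaternary carbons is too hindered to react.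

Step 10
Reactants: 15 tertiary alcohol
Product: 16 target CNP0313870.1
Conditions: BF3·OEt2 (2.5 equiv), CH2Cl2, −60 to −20 °C; Et3N, aq. NaHCO3
Reagents that add atoms: none
Why: BF3 ionises the tertiary alcohol on C7 to the 2-propyl cation C8, which is captured by C1, the central carbon of the enolised 2-acyl-1,3-dione, forming the C1–C8 bond between two quaternary carbons and closing the cyclohexanone ring C1–C9–C5–C6–C7–C8. The closest known reaction type is the boron trifluoride-mediated C-alkylation of β-dicarbonyl compounds by tertiary alcohols, here intramolecular and analogous to the cation–enol cyclisations that close bicyclo[3.3.1]nonane acylphloroglucinols. The six-membered ring closes exo at the cationic carbon, enol-endo through the C9 enol or enol-exo through the C2 enol, both allowed modes, and easily because C8 hangs directly over C1 in the bicyclo[4.3.1]decane. The only new stereocentre, C1, is fixed by the cage, since bonding is possible only on the face of planar C1 that faces C8, which leaves the isobutyryl group exo. The step needs carbon rather than oxygen capture and ionisation at C8 rather than protonation of the geranyl alkenes; the first is secured because a tertiary alkyl enol ether re-ionises under the Lewis acid whereas C-alkylation is irreversible, the second by generating the cation from the alcohol under aprotic conditions at low temperature.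

**Compound list**
1 | 2,2-dimethylcyclopentan-1-one | CC1(C)CCCC1=O | starting material
2 | methyl 3,3-dimethyl-2-oxocyclopentane-1-carboxylate (racemic) | COC(=O)C1CCC(C)(C)C1=O | intermediate
3 | methyl (1R,2S)-2-hydroxy-3,3-dimethylcyclopentane-1-carboxylate | O[C@@H]1C(C)(C)CC[C@H]1C(=O)OC | intermediate
4 | methyl (1R,2S)-3,3-dimethyl-2-(phenoxycarbonothioyloxy)cyclopentane-1-carboxylate | S=C(Oc1ccccc1)O[C@@H]2C(C)(C)CC[C@H]2C(=O)OC | intermediate
5 | 2,3-dibromoprop-1-ene | C=C(Br)CBr | starting material
6 | methyl (1R,2S)-2-(2-bromoprop-2-en-1-yl)-3,3-dimethylcyclopentane-1-carboxylate | C=C(Br)C[C@@H]1C(C)(C)CC[C@H]1C(=O)OC | intermediate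
7 | 1-methyl 1-phenyl (1R,2R)-2-(2-bromoprop-2-en-1-yl)-3,3-dimethylcyclopentane-1,1-dicarboxylate | C=C(Br)C[C@@H]1C(C)(C)CC[C@]1(C(=O)Oc2ccccc2)C(=O)OC | intermediate
8 | 5-methylhexane-2,4-dione | CC(=O)CC(=O)C(C)C | starting material
9 | methyl (1S,2R)-2-(2-bromoprop-2-en-1-yl)-3,3-dimethyl-1-(6-methyl-3,5-dioxoheptanoyl)cyclopentane-1-carboxylate | C=C(Br)C[C@@H]1C(C)(C)CC[C@]1(C(=O)CC(=O)CC(=O)C(C)C)C(=O)OC | intermediate (not isolated)
10 | 1-(2-bromoprop-2-en-1-yl)-2,2-dimethyl-7-(2-methylpropanoyl)spiro[4.5]decane-6,8,10-trione (dienol form; C6 carbonyl cis to the bromoallyl group) | C=C(Br)C[C@@H]1C(C)(C)CC[C@]12C(O)=C(C(=O)C(C)C)C(=O)C=C2O | intermediate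
11 | geranyl bromide, (2E)-1-bromo-3,7-dimethylocta-2,6-diene | CC(C)=CCC/C(C)=C/CBr | starting material
12 | 1-(2-bromoprop-2-en-1-yl)-9-[(2E)-3,7-dimethylocta-2,6-dien-1-yl]-2,2-dimethyl-7-(2-methylpropanoyl)spiro[4.5]decane-6,8,10-trione (dienol form) | C=C(Br)C[C@@H]1C(C)(C)CC[C@]12C(O)=C(C(=O)C(C)C)C(=O)C(C/C=C(\C)CCC=C(C)C)=C2O | intermediate
13 | methyl 2-({9-[(2E)-3,7-dimethylocta-2,6-dien-1-yl]-2,2-dimethyl-7-(2-methylpropanoyl)-6,8,10-trioxospiro[4.5]decan-1-yl}methyl)prop-2-enoate (dienol form) | COC(=O)C(=C)C[C@@H]1C(C)(C)CC[C@]12C(O)=C(C(=O)C(C)C)C(=O)C(C/C=C(\C)CCC=C(C)C)=C2O | intermediate (not isolated)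
14 | tricyclic methyl ester (cyclopentane-fused bicyclo[4.3.1]decane trione; geranyl on C5, endo CO2Me on C7, enolised isobutyryl-bearing C1) | CC(C)=CCC/C(C)=C/C[C@@]12C[C@H](C(=O)OC)C[C@@H]3C(C)(C)CC[C@]3(C1=O)C(O)=C(C(=O)C(C)C)C2=O | intermediate
15 | tertiary alcohol (as 14 with endo C(CH3)2OH on C7) | CC(C)=CCC/C(C)=C/C[C@@]12C[C@H](C(C)(C)O)C[C@@H]3C(C)(C)CC[C@]3(C1=O)C(O)=C(C(=O)C(C)C)C2=O | intermediate
16 | target CNP0313870.1 | CC(C)=CCC/C(C)=C/C[C@@]12C[C@H]3C[C@@H]4C(C)(C)CC[C@]4(C1=O)C(=O)[C@@](C(=O)C(C)C)(C2=O)C3(C)C | target

**Step count and risks**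
Total steps: 10. Longest linear sequence: 10 (from 1).

The three steps most likely to fail:

1. Step 10. The cation may be captured by an enol oxygen or lose a proton to an alkene faster than the C–C bond forms, and the acid released may start cyclisation of the geranyl chain. The fallback sets out from 15 and comes back at 16. The enol is first O-methylated (Me3SiCHN2, MeOH/toluene) to the methyl enol ether F1, drawn as the C2 regioisomer. The tertiary alcohol is then ionised with Me3SiOTf or BF3·OEt2 at −78 °C next to a neutral enol ether, which carries no acidic proton and whose oxygen cannot give a stable O-alkyl product. The oxocarbenium ion left after C–C bond formation loses its methyl group on aqueous work-up and gives 16.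

2. Step 8. The conjugate addition that makes the quaternary C5 may be slow on the weakly electrophilic acrylate (reversible oxygen addition instead), and the vinylpalladium intermediate may be intercepted by the internal enolate before carbon monoxide inserts. The fallback sets out from 12 and comes back at 15. Stille coupling with tributyl(1-ethoxyvinyl)stannane (Pd(PPh3)4, CuI, DMF) gives the 2-ethoxydiene F2. This is hydrolysed on mildly acidic work-up to the α-methylene ketone F3, a much stronger acceptor, which closes under DBU to the bicyclic methyl ketone F4. A single MeMgBr/CeCl3 addition then gives 15.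

3. Step 6. The dianion may attack the methyl ester instead of the phenyl ester, which would exchange C2 and C4 and invert the relation between C3 and C11, or it may fail to attack the shielded quaternary centre, and the ring may close through oxygen to an enol lactone. The fallback sets out from 6 and comes back at 10 through 9. The enolate of 6 (LiN(iPr)2, THF, −78 °C) is trapped with CO2 to give the half-ester acid F5 (carboxyl trans to the bromoallyl group), and oxalyl chloride converts this to the acid chloride F6. Mukaiyama-type acylation of the bis(trimethylsilyl) dienol ether F7 (from 8 with Me3SiCl/Et3N, then LiN(iPr)2/Me3SiCl) at its terminal carbon, with catalytic Me3SiOTf, gives triketo ester 9 after work-up. This is closed to 10 with NaOMe in MeOH.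

Further compounds
F1 | step 10 | methyl enol ether of 15 (methoxy on C2) | CC(C)=CCC/C(C)=C/C[C@@]12C[C@H](C(C)(C)O)C[C@@H]3C(C)(C)CC[C@]3(C1=O)C(OC)=C(C(=O)C(C)C)C2=O
F2 | step 8 | 2-ethoxydiene (12 with C(OEt)=CH2 in place of Br) | CCOC(=C)C(=C)C[C@@H]1C(C)(C)CC[C@]12C(O)=C(C(=O)C(C)C)C(=O)C(C/C=C(\C)CCC=C(C)C)=C2O
F3 | step 8 | α-methylene methyl ketone (12 with acetyl in place of Br) | CC(=O)C(=C)C[C@@H]1C(C)(C)CC[C@]12C(O)=C(C(=O)C(C)C)C(=O)C(C/C=C(\C)CCC=C(C)C)=C2O
F4 | step 8 | bicyclic methyl ketone (as 14 with endo acetyl on C7) | CC(C)=CCC/C(C)=C/C[C@@]12C[C@H](C(C)=O)C[C@@H]3C(C)(C)CC[C@]3(C1=O)C(O)=C(C(=O)C(C)C)C2=O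
F5 | step 6 | (1S,2R)-2-(2-bromoprop-2-en-1-yl)-1-(methoxycarbonyl)-3,3-dimethylcyclopentane-1-carboxylic acid | C=C(Br)C[C@@H]1C(C)(C)CC[C@]1(C(=O)O)C(=O)OC
F6 | step 6 | methyl (1R,2R)-2-(2-bromoprop-2-en-1-yl)-1-(chlorocarbonyl)-3,3-dimethylcyclopentane-1-carboxylate | C=C(Br)C[C@@H]1C(C)(C)CC[C@]1(C(=O)Cl)C(=O)OC
F7 | step 6 | 5-methyl-2,4-bis(trimethylsilyloxy)hexa-1,3-diene | C=C(O[Si](C)(C)C)C=C(O[Si](C)(C)C)C(C)C
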